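**Conventions.** The central ring is numbered C1 (3-acetoxybutanoyloxy), C2 (OH), C3 (aryl), C4 (benzoyloxy), C5 (OH), C6 (aryl); the same atom labels are used for the open-chain precursors. Compound numbers are those of the steps and of the compound list.

## Analysis of the target

The target (21) is a para-terphenyl whose central benzene ring is fully substituted: an ester of (3R)-3-acetoxybutanoic acid at C1, a free hydroxyl at C2, a 4-hydroxyphenyl ring at C3, a benzoate at C4, a free hydroxyl at C5 and a second 4-hydroxyphenyl ring at C6. Without the two acyl groups the central ring would consist of three symmetry-related pairs of substituents, so the difficulty lies less in the carbon skeleton than in telling four ring oxygens apart and placing two different esters para to each other (C1, C4) while C2 and C5 stay free. The only stereocentre is C3 of the butanoyl chain (R); it is remote from the ring, not alpha to a carbonyl, and has no partner to be related to, so it is best bought. The sensitive points are the two aryl esters that each sit next to a free phenol (base invites a 1,2-acyl shift from C1 to C2 or from C4 to C5), the 3-acetoxy ester (loss of acetic acid by beta-elimination) and the electron-rich hydroquinone (oxidation). Read in reverse, the last point helps: 21 is the two-electron reduction product of a 2,5-diacyloxy-1,4-benzoquinone in which C2 and C5 are carbonyls and no acyl shift is possible. The plan rests on the fact that C4 and C5 are neighbouring oxygen-bearing ring carbons that can both be ester carbons. They are the two ends of the chain C4–C3(aryl)–C2(O)–C1(O)–C6(aryl)–C5, which two arylacetate units (C3/C4 and C6/C5) and one oxalate unit (C1/C2) assemble. Joining C4 to C5 closes the ring with every substituent already in place.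

## Retrosynthetic reasoning

**21 back to 19.** The last disconnection cuts no skeletal bond: it restores the two benzyl–oxygen bonds on the outer rings and takes C2 and C5 back to quinone carbonyls. This puts every acylation before a neutral final step, at an oxidation level where the esters cannot migrate. The forward reaction must reduce the quinone (to 20) and hydrogenolyse two benzyl ethers without touching three esters.

**19 back to 15 and 18.** The acyl C–O bond at C1 is cut last among the esters because the beta-acetoxy ester is the most fragile group. The hydroxyquinone 15 has a single acidic hydroxyl, so the acylation has no competitor. The acid chloride 18 comes from 17 and that from the chiral-pool acid 16; no bond to the stereocentre is ever broken.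

**15 back to 14 and 13.** First the O–CH3 bond at C1 is restored (14), then the quinone is taken back to a para-methoxyphenol (13), with the C5 hydroxyl free and C2 carrying a methyl ether. This is where the para relationship of the two esters is decided: in 13 the free hydroxyl at C5 lies para to C2, so oxidation removes the methyl group at C2 and spares the one at C1, which is para to the benzoate at C4. The forward steps are a two-electron oxidation and a dealkylation at the methyl carbon, a mechanism that cannot touch an acyl group.

**13 back to 11 and 12, and 11 back to 10.** The benzoate C–O bond at C4 is cut. The catechol 11 has a mirror plane through the C4–C5 and C1–C2 bonds, so its two hydroxyls are equivalent: monoacylation raises no regiochemical question, and a benzoyl shift between them gives the same compound. 11 is the desilylated form of 10.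

**10 back to 6 (key disconnection).** The C4–C5 bond is cut. It is the only ring bond whose two carbons can both come from carboxyl groups. Cutting it opens the ring to one symmetric chain that is easy to make. The oxygens at C1/C2 arrive as methyl enol ethers and those at C4/C5 as silyl ethers, so the two pairs differ from the moment the ring exists. The forward reaction must deliver four electrons, join two like-polarised ester carbons, expel the two ester methoxy groups and end at the aromatic oxidation level.

**6 back to 5, then to 2 and 3, then to 1.** The two enol O–CH3 bonds are cut (5), then the C3–C2 and C6–C1 bonds, which a double Claisen condensation of two molecules of 2 with 3 forms (through 4); 2 is the methyl ester of 1. Benzyl is chosen for the outer phenols because it survives base, reducing metal, acid, oxidant and iodide and leaves in the same hydrogenation that reduces the quinone.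

## Alternatives that were turned down

**Alternative 1: enzymatic head-to-tail dimerisation.**
- Disconnection: C3–C4 and C6–C1, each joining the benzylic carbon of one molecule of 4-hydroxyphenylpyruvic acid (A1) to the carboxyl carbon of the other.
- Forward key step: the atromentin-forming synthetase, with its cofactors, loads two molecules of A1 as thioesters, condenses them twice and releases the dihydroxyquinone atromentin (A2).
- For: one step from a commercial acid to the whole skeleton with all six ring substituents, in water, without protecting groups. On step count to the core and on certainty of ring closure it is stronger than the chosen route.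
- Against: it needs an expressed and activated enzyme and is limited in scale. A2 is centrosymmetric, with two equivalent acidic quinone hydroxyls and two free phenols. The target needs two different acyl groups on the quinone oxygens and none on the phenols, so two statistical monoacylations would have to be run on an unprotected tetrol.
- Comparison: the chosen route is purely chemical, masks the outer phenols from the start, and forms the ring with its two oxygen pairs already differentiated.

**Alternative 2: cyclopentadienone Diels–Alder with loss of the bridging carbonyl.**
- Disconnection: C3–C4 and C5–C6; C4 and C5 come from vinylene carbonate (A4), and C3, C2, C1, C6 from the diene of the 3,4-dimethoxy-2,5-diarylcyclopentadienone A3.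
- Forward key step: thermal cycloaddition of A3 and A4, then cheletropic loss of the bridging carbonyl, gives the cyclohexadiene cis-carbonate A5.
- For: both ring bonds form in one convergent step, and the reaction class is better established than the chosen ring closure. It reaches the same differentiation (C4/C5 as a carbonate, C1/C2 as methyl ethers).
- Against: A3 lacks the four aryl groups that make such dienones isolable and should dimerise, and A4 is a sluggish dienophile that needs high temperature. A5 is still two hydrogens above the arene. At the temperature of its formation, a redox-neutral elimination of the carbonate would aromatise the ring with loss of one of the C4/C5 oxygens. A separate dehydrogenation and a carbonate cleavage are needed.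
- Comparison: the chosen route reaches the aromatic oxidation level in the ring-forming operation, from a three-step acyclic precursor.

**Alternative 3: ring expansion of a squarate-derived alkenylcyclobutenone (Moore rearrangement).**
- Disconnection: the C1–C2 bond; a four-membered ring supplies C2 to C5 and a 1-aryl-2-methoxyvinyl group supplies C6 and C1.
- Forward key step: heating the cyclobutenone A6 in an aromatic solvent opens it to a dienylketene, whose ketene carbon (C2) closes onto the methoxy-bearing alkene carbon (C1); tautomerisation gives the hydroquinone A7.
- For: a well-behaved thermal reaction class with the position of all six substituents programmed. The two oxygens that carry esters in the target (C1, C4) arrive as two different ethers (methyl, tert-butyl), and C2/C5 as the free hydroxyls. On precedent and on differentiation it is stronger than the chosen route, which needs a monobenzoylation.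
- Against: A6 needs an unsymmetrical aryl alkoxy cyclobutenedione and a metallated methoxystyrene, each two to three steps, joined regioselectively, so the sequence before the ring is roughly twice as long and linear. In A7 the ethers at C1/C4 must still be exchanged for esters next to free hydroxyls. This again means oxidation to the quinone, dealkylation, acylation, a methyl cleavage beside an ester, and acylation, so the endgame is no shorter.
- Comparison: the chosen route uses the hidden symmetry of the target. The whole skeleton comes from two arylacetates and one oxalate in two operations, and the monobenzoylation is regiochemically trivial because of that symmetry.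

Key step: step 4

Assumption: 6 is drawn as the (2Z,4Z) isomer expected from methylation of the chelated enolates; an E isomer should enter step 4 equally well, because the reduction turns both enol ether double bonds into single bonds.

## Route

Step 1
Reactants: 1 4-(benzyloxy)phenylacetic acid
Product: 2 methyl [4-(benzyloxy)phenyl]acetate
Conditions: MeOH, H2SO4 (cat.), reflux
Reagents that add atoms: methanol, CO
Why: Fischer esterification driven by the solvent excess; the aryl benzyl ether is stable to catalytic acid in methanol.

Step 2
Reactants: 2 methyl [4-(benzyloxy)phenyl]acetate (2 equiv); 3 dimethyl oxalate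
Product: 5 dimethyl (2Z,4Z)-2,5-bis[4-(benzyloxy)phenyl]-3,4-dihydroxyhexa-2,4-dienedioate, via mono-condensation keto diester 4 (not isolated)
Conditions: NaH (2.5 equiv), THF, 0 °C → reflux; then cold 1 M HCl
Reagents that add atoms: none
Why: Double crossed Claisen condensation: 3 cannot enolise, and each condensation is pulled forward by deprotonation of the new beta-keto ester. The 3,4-diketone should be obtained as its doubly hydrogen-bonded bis-enol, which holds the C3–C2 and C6–C1 bonds of the later ring.

Step 3
Reactants: 5 dimethyl (2Z,4Z)-2,5-bis[4-(benzyloxy)phenyl]-3,4-dihydroxyhexa-2,4-dienedioate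
Product: 6 dimethyl (2Z,4Z)-2,5-bis[4-(benzyloxy)phenyl]-3,4-dimethoxyhexa-2,4-dienedioate
Conditions: Me2SO4, K2CO3, acetone, reflux
Reagents that add atoms: dimethyl sulfate, COS(=O)(=O)OC
Why: O-alkylation of the potassium enolates of a strongly enolised alpha-aryl beta-keto ester by a hard electrophile, the method used to make beta-methoxyacrylates. C-methylation would have to build a quaternary aryl-bearing carbon and is disfavoured.

Step 4
Reactants: 6 dimethyl (2Z,4Z)-2,5-bis[4-(benzyloxy)phenyl]-3,4-dimethoxyhexa-2,4-dienedioate
Product: 10 3,6-bis[4-(benzyloxy)phenyl]-1,2-dimethoxy-4,5-bis(trimethylsilyloxy)benzene, via bis(silyl ketene acetal) triene 7 (not isolated), via ring-closed diene bis-ketal 8 (not isolated), via dimethoxy-ortho-quinone 9 (not isolated)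
Conditions: Mg turnings (activated, excess), Me3SiCl (6 equiv), DMF, 0 °C → rt, slow addition of 6, argon; non-aqueous work-up
Reagents that add atoms: chlorotrimethylsilane, C[Si](C)(C)Cl
Why: Proposed new method: magnesium should transfer two electrons into the low-lying LUMO of the conjugated dienedioate 6, and Me3SiCl should trap the resulting dienolate on oxygen as the bis(silyl ketene acetal) 7, whose double bonds are C4=C3, C2=C1 and C6=C5, so the alkene geometry of 6 no longer matters and only a cis C2=C1 bond is needed, which chelation of Mg2+ by the two vicinal methoxy groups should favour. The central six-membered ring then closes between C4 and C5 by a thermal disrotatory 6π-electrocyclisation of this triene (or, before silylation, by combination of the two ketyl-like termini of the dianion, the usual acyloin pathway) to give 8. With MgCl2 and Me3SiCl each mixed methyl silyl ketal of 8 should ionise and lose Me3SiOMe, giving the ortho-quinone 9; 9 is reduced far more easily than 6, so two more electrons and two Me3SiCl convert it into the aromatic bis-silyl ether 10. The closest known reactions are the Rühlmann acyloin condensation of 1,6-diesters (sodium, Me3SiCl) and the Mg/Me3SiCl reductions of conjugated esters and quinones in DMF; new is their use on a conjugated 1,6-diester with aromatisation as the driving force. No stereocentre is formed. The step needs carbonyl–carbonyl coupling to beat conjugate reduction, C-silylation and intermolecular hydrodimerisation. The beta carbons C2 and C1 are fully substituted and already bonded to each other, coupling through the alpha carbons C3 and C6 would give a four-membered ring, and slow addition at high dilution should keep the process intramolecular.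

Step 5
Reactants: 10 3,6-bis[4-(benzyloxy)phenyl]-1,2-dimethoxy-4,5-bis(trimethylsilyloxy)benzene
Product: 11 3,6-bis[4-(benzyloxy)phenyl]-4,5-dimethoxybenzene-1,2-diol
Conditions: 1 M HCl, THF, 0 °C → rt, argon
Reagents that add atoms: none
Why: Acid hydrolysis of aryl trimethylsilyl ethers, which leaves methyl and benzyl ethers alone. Air is excluded because the electron-rich catechol is easily oxidised.

Step 6
Reactants: 11 3,6-bis[4-(benzyloxy)phenyl]-4,5-dimethoxybenzene-1,2-diol; 12 benzoyl chloride (1.0 equiv)
Product: 13 3,6-bis[4-(benzyloxy)phenyl]-2-hydroxy-4,5-dimethoxyphenyl benzoate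
Conditions: Et3N (1.1 equiv), CH2Cl2, −78 → 0 °C, argon
Reagents that add atoms: none
Why: O-acylation of the catechol monoanion. The two hydroxyls are mirror-related, so only one monoester exists and a 1,2-benzoyl shift is degenerate. The second acylation should be slower because the remaining hydroxyl is hydrogen-bonded to the new ester and flanked by an aryl ring.

Step 7
Reactants: 13 3,6-bis[4-(benzyloxy)phenyl]-2-hydroxy-4,5-dimethoxyphenyl benzoate
Product: 14 2,5-bis[4-(benzyloxy)phenyl]-4-methoxy-3,6-dioxocyclohexa-1,4-dien-1-yl benzoate
Conditions: (NH4)2Ce(NO3)6 (2.2 equiv), MeCN–H2O, 0 °C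
Reagents that add atoms: water, O
Why: Oxidative demethylation of a para-methoxyphenol: two one-electron oxidations by tetravalent cerium give the phenoxonium ion, water adds at C2 (para to the C5 hydroxyl, where the methoxy group stabilises the cation) and methanol is lost. The methyl ether at C1 is spared, which fixes it para to the benzoate at C4; the free phenol is oxidised far more readily than the aryl benzyl ethers.

Step 8
Reactants: 14 2,5-bis[4-(benzyloxy)phenyl]-4-methoxy-3,6-dioxocyclohexa-1,4-dien-1-yl benzoate
Product: 15 2,5-bis[4-(benzyloxy)phenyl]-4-hydroxy-3,6-dioxocyclohexa-1,4-dien-1-yl benzoate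
Conditions: LiI (3 equiv), EtOAc, 60 °C, dark, argon; then 0.5 M HCl
Reagents that add atoms: none
Why: SN2 dealkylation: the methoxyquinone is the vinylogous methyl ester of an acid about as strong as a carboxylic acid, so iodide attacks the methyl carbon as it does in the cleavage of methyl esters with LiI. This mechanism cannot remove the benzoyl group, and the aryl benzyl ethers offer a far poorer leaving group. A benzoyl shift to the neighbouring oxygen of the delocalised anion gives back the same compound.

Step 9
Reactants: 16 (R)-3-hydroxybutanoic acid
Product: 17 (3R)-3-acetoxybutanoic acid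
Conditions: AcCl (1.5 equiv), CH2Cl2, 0 °C → rt; then H2O
Reagents that add atoms: acetyl chloride, CC(=O)Cl
Why: Base-free O-acetylation of a hydroxy acid. No bond to the stereocentre is broken, so the R configuration is kept; water hydrolyses any mixed anhydride.

Step 10
Reactants: 17 (3R)-3-acetoxybutanoic acid
Product: 18 (3R)-3-acetoxybutanoyl chloride
Conditions: (COCl)2 (1.2 equiv), DMF (cat.), CH2Cl2, 0 °C → rt; evaporate
Reagents that add atoms: oxalyl chloride, O=C(Cl)C(=O)Cl
Why: Acid chloride formation through the Vilsmeier-type chloroiminium species, without base, so acetic acid is not eliminated. The stereocentre is beta to the carbonyl and is not affected.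

Step 11
Reactants: 15 2,5-bis[4-(benzyloxy)phenyl]-4-hydroxy-3,6-dioxocyclohexa-1,4-dien-1-yl benzoate; 18 (3R)-3-acetoxybutanoyl chloride
Product: 19 4-(benzoyloxy)-2,5-bis[4-(benzyloxy)phenyl]-3,6-dioxocyclohexa-1,4-dien-1-yl (3R)-3-acetoxybutanoate
Conditions: pyridine (1.5 equiv), CH2Cl2, −20 → 0 °C
Reagents that add atoms: none
Why: O-acylation of the only acidic hydroxyl; the weak base pyridine acts through the acylpyridinium ion and not through a ketene, which limits beta-elimination. Acylation on the C1 oxygen gives the para-quinone, the more stable of the two possible ambident products; the stereocentre is carried through untouched.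

Step 12
Reactants: 19 4-(benzoyloxy)-2,5-bis[4-(benzyloxy)phenyl]-3,6-dioxocyclohexa-1,4-dien-1-yl (3R)-3-acetoxybutanoate
Product: 21 4-(benzoyloxy)-2,5-dihydroxy-3,6-bis(4-hydroxyphenyl)phenyl (3R)-3-acetoxybutanoate, via dibenzyl ether hydroquinone 20 (not isolated)
Conditions: H2 (1 atm), 10% Pd/C, EtOAc–THF, rt
Reagents that add atoms: none
Why: Catalytic hydrogenation: the quinone should be reduced first to the hydroquinone 20, then the two aryl benzyl ethers are hydrogenolysed. Aryl esters and the acetate are inert, the neutral medium gives no base to trigger acyl migration, and the stereocentre has no reducible bond.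

## Compound list

1 | 4-(benzyloxy)phenylacetic acid | O=C(O)Cc1ccc(OCc2ccccc2)cc1 | starting material
2 | methyl [4-(benzyloxy)phenyl]acetate | COC(=O)Cc1ccc(OCc2ccccc2)cc1 | intermediate
3 | dimethyl oxalate | COC(=O)C(=O)OC | starting material
4 | dimethyl 2-[4-(benzyloxy)phenyl]-3-oxobutanedioate (racemic, enolised; not isolated) | COC(=O)C(=O)C(C(=O)OC)c1ccc(OCc2ccccc2)cc1 | intermediate
5 | dimethyl (2Z,4Z)-2,5-bis[4-(benzyloxy)phenyl]-3,4-dihydroxyhexa-2,4-dienedioate | COC(=O)/C(-c1ccc(OCc2ccccc2)cc1)=C(\O)C(/O)=C(-c1ccc(OCc2ccccc2)cc1)/C(=O)OC | intermediate
6 | dimethyl (2Z,4Z)-2,5-bis[4-(benzyloxy)phenyl]-3,4-dimethoxyhexa-2,4-dienedioate | COC(=O)/C(-c1ccc(OCc2ccccc2)cc1)=C(\OC)C(/OC)=C(-c1ccc(OCc2ccccc2)cc1)/C(=O)OC | intermediate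
7 | (3Z)-2,5-bis[4-(benzyloxy)phenyl]-1,3,4,6-tetramethoxy-1,6-bis(trimethylsilyloxy)hexa-1,3,5-triene (terminal geometry open; not isolated) | COC(O[Si](C)(C)C)=C(-c1ccc(OCc2ccccc2)cc1)/C(OC)=C(OC)\C(-c1ccc(OCc2ccccc2)cc1)=C(OC)O[Si](C)(C)C | intermediate
8 | 1,4-bis[4-(benzyloxy)phenyl]-2,3,5,6-tetramethoxy-5,6-bis(trimethylsilyloxy)cyclohexa-1,3-diene (relative configuration open; not isolated) | COC1=C(-c2ccc(OCc3ccccc3)cc2)C(OC)(O[Si](C)(C)C)C(OC)(O[Si](C)(C)C)C(-c2ccc(OCc3ccccc3)cc2)=C1OC | intermediate
9 | 3,6-bis[4-(benzyloxy)phenyl]-4,5-dimethoxycyclohexa-3,5-diene-1,2-dione (not isolated) | COC1=C(-c2ccc(OCc3ccccc3)cc2)C(=O)C(=O)C(-c2ccc(OCc3ccccc3)cc2)=C1OC | intermediate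
10 | 3,6-bis[4-(benzyloxy)phenyl]-1,2-dimethoxy-4,5-bis(trimethylsilyloxy)benzene | COc1c(OC)c(-c2ccc(OCc3ccccc3)cc2)c(O[Si](C)(C)C)c(O[Si](C)(C)C)c1-c1ccc(OCc2ccccc2)cc1 | intermediate
11 | 3,6-bis[4-(benzyloxy)phenyl]-4,5-dimethoxybenzene-1,2-diol | COc1c(OC)c(-c2ccc(OCc3ccccc3)cc2)c(O)c(O)c1-c1ccc(OCc2ccccc2)cc1 | intermediate
12 | benzoyl chloride | O=C(Cl)c1ccccc1 | starting material
13 | 3,6-bis[4-(benzyloxy)phenyl]-2-hydroxy-4,5-dimethoxyphenyl benzoate | COc1c(OC)c(-c2ccc(OCc3ccccc3)cc2)c(OC(=O)c2ccccc2)c(O)c1-c1ccc(OCc2ccccc2)cc1 | intermediate
14 | 2,5-bis[4-(benzyloxy)phenyl]-4-methoxy-3,6-dioxocyclohexa-1,4-dien-1-yl benzoate | COC1=C(-c2ccc(OCc3ccccc3)cc2)C(=O)C(OC(=O)c2ccccc2)=C(-c2ccc(OCc3ccccc3)cc2)C1=O | intermediate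
15 | 2,5-bis[4-(benzyloxy)phenyl]-4-hydroxy-3,6-dioxocyclohexa-1,4-dien-1-yl benzoate | OC1=C(-c2ccc(OCc3ccccc3)cc2)C(=O)C(OC(=O)c2ccccc2)=C(-c2ccc(OCc3ccccc3)cc2)C1=O | intermediate
16 | (R)-3-hydroxybutanoic acid | C[C@@H](O)CC(=O)O | starting material
17 | (3R)-3-acetoxybutanoic acid | CC(=O)O[C@H](C)CC(=O)O | intermediate
18 | (3R)-3-acetoxybutanoyl chloride | CC(=O)O[C@H](C)CC(=O)Cl | intermediate
19 | 4-(benzoyloxy)-2,5-bis[4-(benzyloxy)phenyl]-3,6-dioxocyclohexa-1,4-dien-1-yl (3R)-3-acetoxybutanoate | CC(=O)O[C@H](C)CC(=O)OC1=C(-c2ccc(OCc3ccccc3)cc2)C(=O)C(OC(=O)c2ccccc2)=C(-c2ccc(OCc3ccccc3)cc2)C1=O | intermediate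
20 | 4-(benzoyloxy)-3,6-bis[4-(benzyloxy)phenyl]-2,5-dihydroxyphenyl (3R)-3-acetoxybutanoate (not isolated) | CC(=O)O[C@H](C)CC(=O)Oc1c(O)c(-c2ccc(OCc3ccccc3)cc2)c(OC(=O)c2ccccc2)c(O)c1-c1ccc(OCc2ccccc2)cc1 | intermediate
21 | 4-(benzoyloxy)-2,5-dihydroxy-3,6-bis(4-hydroxyphenyl)phenyl (3R)-3-acetoxybutanoate | CC(=O)O[C@H](C)CC(=O)Oc1c(O)c(-c2ccc(O)cc2)c(OC(=O)c2ccccc2)c(O)c1-c1ccc(O)cc1 | target

## Step count and least certain steps

Total: 12 steps. Longest linear sequence: 10 steps (steps 1 to 8, 11 and 12); steps 9 and 10 make the acid chloride on a side branch.

**Step 4 (key step, carries the label "Proposed new method:").** The most likely failure is silylation of the reduced chain with the C2=C1 bond trans, which cannot close. Protonation or C-silylation to open-chain dihydro products and intermolecular coupling are the other risks; none has precedent on this substrate class to judge by.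

**Step 8.** Benzoyl transfer between molecules is the main risk, because the hydroxyquinonate that forms is an acyl acceptor and the benzoyloxyquinone an acyl donor; loss of the benzoate or incomplete dealkylation are the others. The fallback sets out from 11 and returns at 15, replacing steps 6 to 8 without extra steps.
- Ag2O oxidises 11 to the ortho-quinone 9, isolated this time.
- Aqueous NaOH in dioxane hydrolyses both vinylogous methyl esters, and acidification gives 2,5-bis[4-(benzyloxy)phenyl]-3,6-dihydroxycyclohexa-2,5-diene-1,4-dione F1.
- One equivalent of 12 with pyridine gives 15; the bis-benzoate is returned to F1 by hydrolysis.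
- No acyl group is present during a dealkylation, at the price of a statistical instead of a programmed differentiation.

**Step 2.** The second condensation may stall at the enolate of 4, whose remaining oxalyl ester is deactivated, or the product may cyclise to a butenolide on acidification. The fallback sets out from 2 and returns at 5. The lithium enolate of 2 (LiN(SiMe3)2, THF, −78 °C, excess) is acylated with N,N'-dimethoxy-N,N'-dimethyloxamide. Each amide is attacked once and the chelated tetrahedral adducts persist until the acidic quench, so the second acylation does not have to attack an ester deactivated by a neighbouring enolate. No new isolated compound arises.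

**Step 6.** Over-acylation to the bis-benzoate, or oxidation of the catechol monoanion by traces of air, may erode the monoester. The fallback sets out from 11 and returns at 13. Trimethyl orthobenzoate with catalytic pyridinium p-toluenesulfonate (toluene, 80 °C) closes the cyclic orthoester 4,7-bis[4-(benzyloxy)phenyl]-2,5,6-trimethoxy-2-phenyl-1,3-benzodioxole F2. Mild aqueous acetic acid opens it, and whichever C–O bond breaks, the product is the monoester 13.

**Step 11.** Base-induced loss of acetic acid from 18 (through the ketene or the enolate), leading to a crotonate ester, is the main risk; acyl exchange between quinone esters is the second. The fallback sets out from 17 and returns at 19. Dicyclohexylcarbodiimide (0.5 equiv) converts 17 into (3R)-3-acetoxybutanoic anhydride F3. 15 is then acylated with F3 under acid catalysis (Sc(OTf)3 cat., MeCN, 0 °C), the type of conditions long used to acylate hydroxyquinones with an anhydride, so no base is present at any point.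

**Step 3.** C-methylation at C3/C6 or base-promoted lactonisation onto the remote ester may compete. The fallback sets out from 5 and returns at 6: Mitsunobu O-methylation (MeOH, PPh3, diisopropyl azodicarboxylate, THF, 0 °C), which alkylates the acidic enols under neutral conditions through the alkoxyphosphonium ion. No new isolated compound arises.

## Further compounds

F1 | step 8 | 2,5-bis[4-(benzyloxy)phenyl]-3,6-dihydroxycyclohexa-2,5-diene-1,4-dione | O=C1C(O)=C(-c2ccc(OCc3ccccc3)cc2)C(=O)C(O)=C1-c1ccc(OCc2ccccc2)cc1
F0 | step 2 | none | none
F2 | step 6 | 4,7-bis[4-(benzyloxy)phenyl]-2,5,6-trimethoxy-2-phenyl-1,3-benzodioxole | COc1c(OC)c(-c2ccc(OCc3ccccc3)cc2)c2OC(OC)(c3ccccc3)Oc2c1-c1ccc(OCc2ccccc2)cc1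
F3 | step 11 | (3R)-3-acetoxybutanoic anhydride | CC(=O)O[C@H](C)CC(=O)OC(=O)C[C@@H](C)OC(C)=O
F0 | step 3 | none | none
A1 | alternative 1 | 4-hydroxyphenylpyruvic acid | O=C(O)C(=O)Cc1ccc(O)cc1
A2 | alternative 1 | atromentin, 2,5-dihydroxy-3,6-bis(4-hydroxyphenyl)-1,4-benzoquinone | O=C1C(O)=C(-c2ccc(O)cc2)C(=O)C(O)=C1-c1ccc(O)cc1
A3 | alternative 2 | 2,5-bis[4-(benzyloxy)phenyl]-3,4-dimethoxycyclopenta-2,4-dien-1-one | COC1=C(-c2ccc(OCc3ccccc3)cc2)C(=O)C(-c2ccc(OCc3ccccc3)cc2)=C1OC
A4 | alternative 2 | vinylene carbonate | O=C1OC=CO1
A5 | alternative 2 | meso (3aR,7aS)-4,7-bis(4-benzyloxyphenyl)-5,6-dimethoxy-3a,7a-dihydro-1,3-benzodioxol-2-one | COC1=C(-c2ccc(OCc3ccccc3)cc2)[C@H]2OC(=O)O[C@H]2C(-c2ccc(OCc3ccccc3)cc2)=C1OC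
A6 | alternative 3 | 2-[4-(benzyloxy)phenyl]-4-{1-[4-(benzyloxy)phenyl]-2-methoxyethenyl}-3-tert-butoxy-4-hydroxycyclobut-2-en-1-one (racemic, alkene geometry open) | COC=C(c1ccc(OCc2ccccc2)cc1)C1(O)C(=O)C(-c2ccc(OCc3ccccc3)cc2)=C1OC(C)(C)C
A7 | alternative 3 | 2,5-bis(4-benzyloxyphenyl)-3-tert-butoxy-6-methoxyhydroquinone | COc1c(O)c(-c2ccc(OCc3ccccc3)cc2)c(OC(C)(C)C)c(O)c1-c1ccc(OCc2ccccc2)cc1
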